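**Retrosynthetic overview**
- The (2S)-flavanone is opened at C2–C1′: the 3,4-dimethoxyphenyl group and the C2 stereocentre come last, by rhodium-catalysed asymmetric conjugate arylation of a 7-O-MOM 6,8-diprenylchromone.
- Ring C is closed before that from O1 onto an ynone carried by C4a; the C4 carbon enters as a formyl group ortho to the C8a hydroxyl (magnesium-directed, so that the prenyl alkenes never meet an electrophilic halogen).
- The strategy rests on ring A: a resorcinol whose C8 prenyl group sits between O7 and O1 (on C8a), with a second prenyl group at C6, hydrogen at C5 and the ring C carbon at C4a. This ring is cut into a four-carbon vinylketene (C7, C4a, C5, C6) and a two-carbon siloxyalkyne (C8, C8a).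
- The vinylketene comes from a dienyl diazomethyl ketone by Wolff rearrangement (four steps from but-3-yn-2-ol and prenyl bromide); the siloxyalkyne comes from methyl 4-methylpent-3-enoate by Kowalski homologation.
- Ring order: ring A (benzannulation), then ring C (chromone), then ring B attached as the arylboron reagent.

Key step: step 6

Assumption: but-3-yn-2-ol is used as the racemate, since its carbinol centre is oxidised away in step 3; "prenyl" means 3-methylbut-2-enyl throughout.

**Step 1**
Reactants: 1 but-3-yn-2-ol (racemic); 2 prenyl bromide (1-bromo-3-methylbut-2-ene)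
Product: 3 7-methyloct-6-en-3-yn-2-ol (racemic)
Conditions: CuI (10 mol %), K2CO3, n-Bu4NI (cat.), DMF, rt
Reagents that add atoms: none
Why: Copper-catalysed coupling of a terminal alkyne with an allylic halide, in which the copper acetylide should attack the unhindered primary terminus of the prenyl electrophile (SN2 rather than SN2′), any branched isomer being removed by chromatography.

**Step 2**
Reactants: 3 7-methyloct-6-en-3-yn-2-ol
Product: 4 (3E)-7-methylocta-3,6-dien-2-ol (racemic)
Conditions: LiAlH4, THF, 0 °C → reflux; aqueous work-up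
Reagents that add atoms: none
Why: Alkoxide-directed trans-hydroalumination of a propargylic alcohol should give the E-allylic alcohol only, and the isolated trisubstituted alkene is inert to LiAlH4.

**Step 3**
Reactants: 4 (3E)-7-methylocta-3,6-dien-2-ol
Product: 5 (3E)-7-methylocta-3,6-dien-2-one
Conditions: activated MnO2 (excess), CH2Cl2, rt
Reagents that add atoms: none
Why: Allylic alcohol oxidation with MnO2 is neutral and heterogeneous, so the doubly allylic C5 methylene should not be drawn into conjugation.

**Step 4**
Reactants: 5 (3E)-7-methylocta-3,6-dien-2-one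
Product: 7 (3E)-1-diazo-7-methylocta-3,6-dien-2-one, via trifluoroacetyl diketone 6 (not isolated)
Conditions: LiN(SiMe3)2, THF, −78 °C; CF3CO2CH2CF3, −78 °C; aq. HCl work-up; then MsN3, Et3N, H2O, MeCN, rt
Reagents that add atoms: methanesulfonyl azide, CS(=O)(=O)N=[N+]=[N-]; 2,2,2-trifluoroethyl trifluoroacetate, O=C(OCC(F)(F)F)C(F)(F)F (its atoms stay only in intermediate 6)
Why: Detrifluoroacetylative diazo transfer (Danheiser variant of the Regitz deacylative transfer), in which the kinetic methyl enolate is trifluoroacetylated and the activated diketone accepts the diazo group with loss of the trifluoroacetyl unit; this avoids the acyl chloride/diazomethane route, which fails with enones through pyrazoline formation.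

**Step 5**
Reactants: 8 methyl 4-methylpent-3-enoate
Product: 11 triisopropyl[(5-methylhex-4-en-1-yn-1-yl)oxy]silane, via dibromo enolate 9 (not isolated), via lithium ynolate 10 (not isolated)
Conditions: CH2Br2, lithium 2,2,6,6-tetramethylpiperidide (LiTMP), THF, −78 °C; add 8; n-BuLi, −78 °C → rt; i-Pr3SiOTf, −78 → 0 °C
Reagents that add atoms: dibromomethane, BrCBr; triisopropylsilyl trifluoromethanesulfonate, CC(C)[Si](OS(=O)(=O)C(F)(F)F)(C(C)C)C(C)C
Why: Kowalski ester homologation stopped at the ynolate, in which LiCHBr2 adds to the ester, bromine–lithium exchange on the dibromo enolate triggers a carbenoid 1,2-shift of the homoallylic group, and the bulky silyl triflate traps the ynolate on oxygen.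

**Step 6**
Reactants: 7 (3E)-1-diazo-7-methylocta-3,6-dien-2-one; 11 triisopropyl[(5-methylhex-4-en-1-yn-1-yl)oxy]silane (1.3 equiv)
Product: 16 2,6-bis(3-methylbut-2-enyl)-3-(triisopropylsilyloxy)phenol, via vinylketene 12 (not isolated), via vinylcyclobutenone 13 (not isolated), via dienylketene 14 (not isolated), via cyclohexadienone 15 (not isolated)
Conditions: hν (254 nm, low-pressure Hg lamp, quartz), ClCH2CH2Cl, rt; then 80 °C
Reagents that add atoms: none
Why: Photochemical Wolff rearrangement of 7 expels N2 and shifts the dienyl group to the diazo carbon (forming C4a–C5) to give vinylketene 12, whose carbonyl carbon (future C7) is attacked by the nucleophilic, prenyl-bearing carbon of the siloxyalkyne in a [2+2] cycloaddition that forms C7–C8 and C4a–C8a (cyclobutenone 13). Four-electron electrocyclic opening of 13 (light or heat) cleaves the former ketene bond C7–C4a to give dienylketene 14, which closes ring A as a six-membered carbocycle by thermal six-electron electrocyclisation forming C6–C7, and cyclohexadienone 15 aromatises by tautomerisation. The closest known reaction type is the Danheiser benzannulation of α,β-unsaturated diazomethyl ketones with trialkylsiloxyalkynes to give resorcinol monosilyl ethers. No stereocentre survives, since the sp3 carbon of 15 is lost on enolisation. The step needs regiocontrol, secured by the polarisation of the ynol ether toward the electrophilic ketene carbon so that the alkyne prenyl group ends at C8 between the two oxygens, and chemoselectivity for the alkyne over the isolated trisubstituted alkenes, secured by the far higher nucleophilicity of the siloxyalkyne and by the E geometry of the enone, which holds the tethered alkene and the allylic methylene away from the ketene so that neither intramolecular [2+2] addition nor 1,5-hydrogen shift is geometrically possible. The product carries a free hydroxyl at C7 and a silyl ether at C8a, and C4a is the only position ortho to the C8a oxygen left unsubstituted.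

**Step 7**
Reactants: 16 2,6-bis(3-methylbut-2-enyl)-3-(triisopropylsilyloxy)phenol
Product: 17 triisopropyl[3-(methoxymethoxy)-2,4-bis(3-methylbut-2-enyl)phenoxy]silane
Conditions: NaH, MOMCl, THF/DMF, 0 °C → rt
Reagents that add atoms: chloromethyl methyl ether, COCCl
Why: Williamson-type O-alkylation of the sodium phenoxide with the small, highly reactive chloromethyl ether should overcome the two flanking prenyl groups, and the silyl ether is stable to NaH.

**Step 8**
Reactants: 17 triisopropyl[3-(methoxymethoxy)-2,4-bis(3-methylbut-2-enyl)phenoxy]silane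
Product: 18 3-(methoxymethoxy)-2,4-bis(3-methylbut-2-enyl)phenol
Conditions: n-Bu4NF, THF, 0 °C
Reagents that add atoms: none
Why: Fluoride-driven cleavage of the aryl silyl ether (Si–F bond formation) frees the C8a hydroxyl alone, the MOM acetal and the alkenes being inert.

**Step 9**
Reactants: 18 3-(methoxymethoxy)-2,4-bis(3-methylbut-2-enyl)phenol
Product: 20 2-hydroxy-4-(methoxymethoxy)-3,5-bis(3-methylbut-2-enyl)benzaldehyde, via salicyl alcohol 19 (not isolated)
Conditions: MgCl2, Et3N, (CH2O)n, MeCN, reflux; cold dilute citric acid work-up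
Reagents that add atoms: formaldehyde (as paraformaldehyde), C=O
Why: Casnati–Skattebøl ortho-formylation, in which the magnesium phenoxide delivers formaldehyde to the only free ortho position (C4a) and the resulting benzylic alkoxide is oxidised by hydride transfer to a second formaldehyde; no electrophilic halogen is used, which an ortho-prenyl phenol would answer by haloetherification.

**Step 10**
Reactants: 20 2-hydroxy-4-(methoxymethoxy)-3,5-bis(3-methylbut-2-enyl)benzaldehyde
Product: 21 2-(1-hydroxyprop-2-yn-1-yl)-5-(methoxymethoxy)-4,6-bis(3-methylbut-2-enyl)phenol (racemic)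
Conditions: HC≡CMgBr (3 equiv), THF, 0 °C → rt; aq. NH4Cl
Reagents that add atoms: ethynylmagnesium bromide, C#C[Mg]Br
Why: Grignard 1,2-addition to the salicylaldehyde, the first equivalent being spent on the phenol, should give the propargylic alcohol, whose carbinol centre is removed in the next step.

**Step 11**
Reactants: 21 2-(1-hydroxyprop-2-yn-1-yl)-5-(methoxymethoxy)-4,6-bis(3-methylbut-2-enyl)phenol
Product: 23 7-(methoxymethoxy)-6,8-bis(3-methylbut-2-enyl)-4H-chromen-4-one, via aryl ynone 22 (not isolated)
Conditions: activated MnO2, CH2Cl2, rt; filter; then K2CO3, acetone, rt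
Reagents that add atoms: none
Why: MnO2 oxidation of the benzylic propargylic alcohol gives the ortho-hydroxyaryl ynone, and the phenoxide should add to its unhindered terminal carbon in a 6-endo-dig oxa-Michael cyclisation that closes ring C as the chromone.

**Step 12**
Reactants: 23 7-(methoxymethoxy)-6,8-bis(3-methylbut-2-enyl)-4H-chromen-4-one; 24 3,4-dimethoxyphenylboronic acid (3 equiv)
Product: 25 (2S)-2-(3,4-dimethoxyphenyl)-7-(methoxymethoxy)-6,8-bis(3-methylbut-2-enyl)-2,3-dihydro-4H-chromen-4-one
Conditions: [RhCl(C2H4)2]2 (2.5 mol %), MeO-F12-BIPHEP (6,6′-dimethoxybiphenyl-2,2′-diyl bis[bis(3,4,5-trifluorophenyl)phosphine], 5.5 mol %), KOH (10 mol %), toluene/H2O, 30 °C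
Reagents that add atoms: none
Why: Hayashi–Miyaura asymmetric 1,4-addition, in which the aryl–rhodium species inserts the C2=C3 bond of the chromone on the face left open by the chiral bisphosphine and water protonates the rhodium enolate; the ligand antipode is the one that delivers the aryl group to the Re face of C2 (to be fixed by a test on chromone itself), which gives 2S, and the nearly base-free, low-temperature conditions are meant to keep the flavanone from opening to the chalcone.

**Step 13**
Reactants: 25 (2S)-2-(3,4-dimethoxyphenyl)-7-(methoxymethoxy)-6,8-bis(3-methylbut-2-enyl)-2,3-dihydro-4H-chromen-4-one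
Product: 26 IN0946, (2S)-2-(3,4-dimethoxyphenyl)-7-hydroxy-6,8-bis(3-methylbut-2-enyl)-2,3-dihydro-4H-chromen-4-one
Conditions: 3 M aq. HCl (cat.), MeOH, rt → 40 °C
Reagents that add atoms: none
Why: Acid-catalysed transacetalisation of the aryl MOM ether to methanol frees the C7 hydroxyl; dilute acid in methanol at low temperature should leave the prenyl groups uncyclised and the C2 centre, which racemises only by base-induced ring opening, intact.

**Compound list**
1 | but-3-yn-2-ol (racemic) | CC(O)C#C | starting material
2 | prenyl bromide (1-bromo-3-methylbut-2-ene) | CC(C)=CCBr | starting material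
3 | 7-methyloct-6-en-3-yn-2-ol (racemic) | CC(O)C#CCC=C(C)C | intermediate
4 | (3E)-7-methylocta-3,6-dien-2-ol (racemic) | CC(O)/C=C/CC=C(C)C | intermediate
5 | (3E)-7-methylocta-3,6-dien-2-one | CC(=O)/C=C/CC=C(C)C | intermediate
6 | (5E)-1,1,1-trifluoro-9-methyldeca-5,8-diene-2,4-dione | O=C(CC(=O)C(F)(F)F)/C=C/CC=C(C)C | intermediate
7 | (3E)-1-diazo-7-methylocta-3,6-dien-2-one | [N-]=[N+]=CC(=O)/C=C/CC=C(C)C | intermediate
8 | methyl 4-methylpent-3-enoate | COC(=O)CC=C(C)C | starting material
9 | lithium 1,1-dibromo-5-methylhexa-1,4-dien-2-olate | [Li+].[O-]C(CC=C(C)C)=C(Br)Br | intermediate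
10 | lithium 5-methylhex-4-en-1-yn-1-olate | [Li+].[O-]C#CCC=C(C)C | intermediate
11 | triisopropyl[(5-methylhex-4-en-1-yn-1-yl)oxy]silane | CC(C)=CCC#CO[Si](C(C)C)(C(C)C)C(C)C | intermediate
12 | (3E)-7-methylocta-1,3,6-trien-1-one (vinylketene) | O=C=C/C=C/CC=C(C)C | intermediate
13 | 2-(3-methylbut-2-enyl)-4-[(1E)-5-methylhexa-1,4-dienyl]-3-(triisopropylsilyloxy)cyclobut-2-en-1-one (racemic) | O=C1C(CC=C(C)C)=C(O[Si](C(C)C)(C(C)C)C(C)C)C1/C=C/CC=C(C)C | intermediate
14 | (3E,5E)-9-methyl-2-(3-methylbut-2-enyl)-3-(triisopropylsilyloxy)deca-1,3,5,8-tetraen-1-one (ketene carbon and C5 cis on C3=C4) | O=C=C(CC=C(C)C)/C(O[Si](C(C)C)(C(C)C)C(C)C)=C\C=C\CC=C(C)C | intermediate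
15 | 2,6-bis(3-methylbut-2-enyl)-3-(triisopropylsilyloxy)cyclohexa-2,4-dien-1-one (racemic) | O=C1C(CC=C(C)C)=C(O[Si](C(C)C)(C(C)C)C(C)C)C=CC1CC=C(C)C | intermediate
16 | 2,6-bis(3-methylbut-2-enyl)-3-(triisopropylsilyloxy)phenol | Oc1c(CC=C(C)C)ccc(O[Si](C(C)C)(C(C)C)C(C)C)c1CC=C(C)C | intermediate
17 | triisopropyl[3-(methoxymethoxy)-2,4-bis(3-methylbut-2-enyl)phenoxy]silane | COCOc1c(CC=C(C)C)ccc(O[Si](C(C)C)(C(C)C)C(C)C)c1CC=C(C)C | intermediate
18 | 3-(methoxymethoxy)-2,4-bis(3-methylbut-2-enyl)phenol | COCOc1c(CC=C(C)C)ccc(O)c1CC=C(C)C | intermediate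
19 | 2-(hydroxymethyl)-5-(methoxymethoxy)-4,6-bis(3-methylbut-2-enyl)phenol | OCc1cc(CC=C(C)C)c(OCOC)c(CC=C(C)C)c1O | intermediate
20 | 2-hydroxy-4-(methoxymethoxy)-3,5-bis(3-methylbut-2-enyl)benzaldehyde | O=Cc1cc(CC=C(C)C)c(OCOC)c(CC=C(C)C)c1O | intermediate
21 | 2-(1-hydroxyprop-2-yn-1-yl)-5-(methoxymethoxy)-4,6-bis(3-methylbut-2-enyl)phenol (racemic) | C#CC(O)c1cc(CC=C(C)C)c(OCOC)c(CC=C(C)C)c1O | intermediate
22 | 1-[2-hydroxy-4-(methoxymethoxy)-3,5-bis(3-methylbut-2-enyl)phenyl]prop-2-yn-1-one | C#CC(=O)c1cc(CC=C(C)C)c(OCOC)c(CC=C(C)C)c1O | intermediate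
23 | 7-(methoxymethoxy)-6,8-bis(3-methylbut-2-enyl)-4H-chromen-4-one | O=c1ccoc2c(CC=C(C)C)c(OCOC)c(CC=C(C)C)cc12 | intermediate
24 | 3,4-dimethoxyphenylboronic acid | COc1ccc(B(O)O)cc1OC | starting material
25 | (2S)-2-(3,4-dimethoxyphenyl)-7-(methoxymethoxy)-6,8-bis(3-methylbut-2-enyl)-2,3-dihydro-4H-chromen-4-one | COc1ccc([C@@H]2CC(=O)c3cc(CC=C(C)C)c(OCOC)c(CC=C(C)C)c3O2)cc1OC | intermediate
26 | IN0946, (2S)-2-(3,4-dimethoxyphenyl)-7-hydroxy-6,8-bis(3-methylbut-2-enyl)-2,3-dihydro-4H-chromen-4-one | COc1ccc([C@@H]2CC(=O)c3cc(CC=C(C)C)c(O)c(CC=C(C)C)c3O2)cc1OC | target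

**Step count and risks**
Total step count: 13. Longest linear sequence: 12 steps (steps 1–4 and 6–13); step 5 is the convergent branch.

Steps most likely to fail:

1. Step 6. The cascade may be diverted by photochemical E-to-Z isomerisation of the dienyl diazoketone followed by a 1,5-hydrogen shift of the Z-vinylketene, by capture of the ketene by a prenyl alkene, or by an incomplete electrocyclic sequence. The fallback gives up the annulation and places the three ring A substituents by successive directed ortho-metalations; it sets out from prenyl bromide 2 (with commercial 1,3-bis(methoxymethoxy)benzene) and comes back at aldehyde 20. Lithiation between the two acetal oxygens (n-BuLi, THF, 0 °C), transmetalation with CuBr·SMe2 and alkylation with 2 should give 1,3-bis(methoxymethoxy)-2-(3-methylbut-2-enyl)benzene F1. A second ortho-lithiation (n-BuLi, TMEDA) and the same copper-mediated prenylation with 2 should give 1,3-bis(methoxymethoxy)-2,4-bis(3-methylbut-2-enyl)benzene F2. A third lithiation at the one remaining position ortho to an acetal oxygen, quenched with DMF, should give 2,4-bis(methoxymethoxy)-3,5-bis(3-methylbut-2-enyl)benzaldehyde F3. Chelation-assisted cleavage of the acetal ortho to the formyl group (MgBr2·OEt2, Et2O, rt) then returns to 20.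

2. Step 12. Insertion of the electron-rich chromone may be slower than protodeboronation of the electron-rich boronic acid, and the enantiomeric purity may erode through base-induced ring opening to the chalcone and reclosure. The fallback replaces catalytic asymmetric arylation by a stoichiometric organocopper addition and resolution; it sets out from chromone 23 and comes back at 25. Copper-catalysed conjugate addition of commercial 3,4-dimethoxyphenylmagnesium bromide in the presence of Me3SiCl (CuBr·SMe2 cat., THF, −78 °C) should give the silyl enol ether 2-(3,4-dimethoxyphenyl)-7-(methoxymethoxy)-6,8-bis(3-methylbut-2-enyl)-4-(trimethylsilyloxy)-2H-chromene F4 (not isolated). Mild aqueous NH4Cl work-up hydrolyses it to racemic 2-(3,4-dimethoxyphenyl)-7-(methoxymethoxy)-6,8-bis(3-methylbut-2-enyl)-2,3-dihydro-4H-chromen-4-one F5. Preparative HPLC on a chiral stationary phase then separates 25 from its (2R)-antipode F6.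

3. Step 5. The lithium bases may deprotonate the acidic, allylic α-position of the β,γ-unsaturated ester instead of allowing addition of LiCHBr2, with loss of material and migration of the double bond. The fallback reaches the same ynolate by oxidation of an acetylide; it sets out from prenyl bromide 2 and comes back at siloxyalkyne 11. Copper-catalysed coupling of 2 with HC≡CMgBr (CuCl cat., THF) should give 5-methylhex-4-en-1-yne F7. Deprotonation with n-BuLi (THF, −78 °C), oxidation of the lithium acetylide with LiOOt-Bu to ynolate 10 and O-silylation with i-Pr3SiOTf return to 11.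

**Further compounds**
F1 | step 6 | 1,3-bis(methoxymethoxy)-2-(3-methylbut-2-enyl)benzene | COCOc1cccc(OCOC)c1CC=C(C)C
F2 | step 6 | 1,3-bis(methoxymethoxy)-2,4-bis(3-methylbut-2-enyl)benzene | COCOc1ccc(CC=C(C)C)c(OCOC)c1CC=C(C)C
F3 | step 6 | 2,4-bis(methoxymethoxy)-3,5-bis(3-methylbut-2-enyl)benzaldehyde | O=Cc1cc(CC=C(C)C)c(OCOC)c(CC=C(C)C)c1OCOC
F4 | step 12 | 2-(3,4-dimethoxyphenyl)-7-(methoxymethoxy)-6,8-bis(3-methylbut-2-enyl)-4-(trimethylsilyloxy)-2H-chromene (racemic) | COc1ccc(C2C=C(O[Si](C)(C)C)c3cc(CC=C(C)C)c(OCOC)c(CC=C(C)C)c3O2)cc1OC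
F5 | step 12 | 2-(3,4-dimethoxyphenyl)-7-(methoxymethoxy)-6,8-bis(3-methylbut-2-enyl)-2,3-dihydro-4H-chromen-4-one (racemic) | COc1ccc(C2CC(=O)c3cc(CC=C(C)C)c(OCOC)c(CC=C(C)C)c3O2)cc1OC
F6 | step 12 | (2R)-2-(3,4-dimethoxyphenyl)-7-(methoxymethoxy)-6,8-bis(3-methylbut-2-enyl)-2,3-dihydro-4H-chromen-4-one | COc1ccc([C@H]2CC(=O)c3cc(CC=C(C)C)c(OCOC)c(CC=C(C)C)c3O2)cc1OC
F7 | step 5 | 5-methylhex-4-en-1-yne | C#CCC=C(C)C
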